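**Retrosynthetic overview**
- The target is the ortho,para-dibromide of debromolaurinterol; both C–Br bonds are made last by electrophilic bromination directed by the phenol.
- The cyclopropane is the last ring formed: phenol-directed Simmons–Smith methylenation of an ortho-(1,2-dimethylcyclopent-2-enyl)phenol, CH2 delivered cis to the aryl group.
- The quaternary benzylic stereocentre comes from a dearomative [3,3] shift (aromatic Claisen) of an enantioenriched aryl cyclopentenyl ether: the cresol ring is dearomatised to an ortho-dienone, then re-aromatises, with 1,3-transfer of chirality from C–O to C–C.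
- The ether comes from m-cresol and (R)-2,3-dimethylcyclopent-2-en-1-ol by Mitsunobu inversion; the alcohol comes from CBS reduction of 2,3-dimethylcyclopent-2-en-1-one.
- Ring order: the arene and the cyclopentene are bought; only the cyclopropane is built (step 4).

Assumption: the SMILES is read as (1S,2R,5R) in the bicyclohexyl unit (aryl cis to the cyclopropane CH2, the two methyl groups cis to each other); 2,3-dimethylcyclopent-2-en-1-one and m-cresol are taken as commercial.

**Route**

Step 1
Reactants: 1 2,3-dimethylcyclopent-2-en-1-one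
Product: 2 (1R)-2,3-dimethylcyclopent-2-en-1-ol
Conditions: (S)-2-methyl-CBS-oxazaborolidine (10 mol %), BH3·SMe2 (0.7 equiv), THF, −20 °C; MeOH, then aq. NH4Cl
Reagents that add atoms: none
Why: Corey–Bakshi–Shibata reduction, in which the methyl-substituted alkenyl arm acts as the large group, so the (S)-catalyst delivers hydride to give the (R)-carbinol (same sense as acetophenone to (R)-1-phenylethanol), while the tetrasubstituted alkene is too hindered to be hydroborated at this temperature.

Step 2
Reactants: 2 (1R)-2,3-dimethylcyclopent-2-en-1-ol; 3 m-cresol (3-methylphenol)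
Product: 4 1-{[(1S)-2,3-dimethylcyclopent-2-en-1-yl]oxy}-3-methylbenzene
Conditions: PPh3 (1.3 equiv), DIAD (1.3 equiv), toluene, −20 → 0 °C
Reagents that add atoms: none
Why: Mitsunobu etherification, in which the phenol (pKa about 10) displaces the activated alcohol by SN2 with inversion, turning the (R)-carbinol into the (S)-aryl ether; the non-polar solvent and low temperature hold back ionisation and SN2' attack at the fully substituted alkene carbon.

Step 3
Reactants: 4 1-{[(1S)-2,3-dimethylcyclopent-2-en-1-yl]oxy}-3-methylbenzene
Product: 6 2-[(1R)-1,2-dimethylcyclopent-2-en-1-yl]-5-methylphenol, via ortho-dienone 5 (not isolated)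
Conditions: Eu(fod)3 [fod = 6,6,7,7,8,8,8-heptafluoro-2,2-dimethyloctane-3,5-dionate] (10 mol %), acid-free CHCl3, 50 °C
Reagents that add atoms: none
Why: Aromatic Claisen rearrangement ([3,3]-sigmatropic), in which the ring carbon ortho to oxygen and para to the methyl group bonds to the methyl-bearing alkene terminus on the same cyclopentene face that oxygen leaves, so the C–O stereocentre is traded for the (S)-quaternary benzylic carbon in dearomatised dienone 5, which enolises at once to phenol 6; the other ortho carbon, flanked by the ring methyl, is too crowded to take a quaternary substituent.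

Step 4
Reactants: 6 2-[(1R)-1,2-dimethylcyclopent-2-en-1-yl]-5-methylphenol
Product: 8 2-[(1S,2R,5R)-1,2-dimethylbicyclo[3.1.0]hexan-2-yl]-5-methylphenol (debromolaurinterol), via iodomethylzinc phenoxide 7 (not isolated)
Conditions: Et2Zn (2.5 equiv), CH2I2 (2.5 equiv), CH2Cl2, 0 °C → rt; aq. NH4Cl
Reagents that add atoms: diiodomethane (ICI)
Why: Furukawa-type Simmons–Smith cyclopropanation directed by the phenoxide, in which the carbenoid bound to oxygen in 7 can reach only the alkene face that carries the aryl group, so CH2 is delivered cis to the aryl ring and fixes C1 as S and C5 as R.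

Step 5
Reactants: 8 2-[(1S,2R,5R)-1,2-dimethylbicyclo[3.1.0]hexan-2-yl]-5-methylphenol
Product: 10 2,4-dibromo-6-[(1S,2R,5R)-1,2-dimethylbicyclo[3.1.0]hexan-2-yl]-3-methylphenol (target), via laurinterol 9 (not isolated)
Conditions: NBS (2.1 equiv), MeCN, −10 → 0 °C, dark
Reagents that add atoms: N-bromosuccinimide (O=C1CCC(=O)N1Br)
Why: Electrophilic aromatic bromination, in which the hydroxyl group sends the first bromine para (giving 9) and the second into the only free ortho position, while the neutral succinimide by-product keeps acid away from the cyclopropane; no stereocentre is touched.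

**Compound list**

| No. | Name | SMILES | Role |
|---|---|---|---|
| 1 | 2,3-dimethylcyclopent-2-en-1-one | CC1=C(C)C(=O)CC1 | starting material |
| 2 | (1R)-2,3-dimethylcyclopent-2-en-1-ol | O[C@@H]1CCC(C)=C1C | intermediate |
| 3 | m-cresol (3-methylphenol) | Cc1cccc(O)c1 | starting material |
| 4 | 1-{[(1S)-2,3-dimethylcyclopent-2-en-1-yl]oxy}-3-methylbenzene | Cc1cccc(O[C@H]2CCC(C)=C2C)c1 | intermediate |
| 5 | ortho-dienone: 6-(1,2-dimethylcyclopent-2-en-1-yl)-3-methylcyclohexa-2,4-dien-1-one; quaternary carbon arranged as in 6 (formally S by priority change); ring CH centre transient, not assigned | O=C1C=C(C)C=CC1[C@]1(C)CCC=C1C | intermediate (not isolated) |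
| 6 | 2-[(1R)-1,2-dimethylcyclopent-2-en-1-yl]-5-methylphenol | Cc1ccc([C@]2(C)CCC=C2C)c(O)c1 | intermediate |
| 7 | iodomethylzinc phenoxide of 6 | Cc1ccc([C@]2(C)CCC=C2C)c(O[Zn]CI)c1 | intermediate (not isolated) |
| 8 | 2-[(1S,2R,5R)-1,2-dimethylbicyclo[3.1.0]hexan-2-yl]-5-methylphenol (debromolaurinterol) | Cc1ccc([C@]2(C)CC[C@@H]3C[C@@]32C)c(O)c1 | intermediate |
| 9 | 4-bromo-2-[(1S,2R,5R)-1,2-dimethylbicyclo[3.1.0]hexan-2-yl]-5-methylphenol (laurinterol) | Cc1c(Br)cc([C@]2(C)CC[C@@H]3C[C@@]32C)c(O)c1 | intermediate (not isolated) |
| 10 | 2,4-dibromo-6-[(1S,2R,5R)-1,2-dimethylbicyclo[3.1.0]hexan-2-yl]-3-methylphenol | Cc1c(Br)cc([C@]2(C)CC[C@@H]3C[C@@]32C)c(O)c1Br | target |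

**Step count**

Total steps: 5. Longest linear sequence: 5 (1 → 2 → 4 → 6 → 8 → 10); m-cresol 3 enters at step 2.

**Steps most likely to fail, with fallbacks**

1. Step 3 (Claisen). The allyl unit gives a doubly methyl-stabilised cation, so the ether may ionise instead of rearranging. That would cause loss of ee, elimination to 1,2-dimethylcyclopentadiene plus m-cresol, or para alkylation. The fallback sets out from 2 and comes back at 6, replacing the sigmatropic shift by a copper-mediated allylic substitution. Alcohol 2 is acylated with picolinoyl chloride (Et3N, DMAP, CH2Cl2) to give (1R)-2,3-dimethylcyclopent-2-en-1-yl pyridine-2-carboxylate F1. Commercial 1-bromo-2-methoxy-4-methylbenzene and Mg in THF give (2-methoxy-4-methylphenyl)magnesium bromide F2. F2 with CuBr·SMe2 and F1 (THF, −20 → 0 °C) reacts by chelation-assisted anti-SN2' attack at the methyl-bearing alkene carbon, on the face opposite the ester. Because the ester keeps the (R)-configuration of 2 and the attack is anti, the product is 1-[(1R)-1,2-dimethylcyclopent-2-en-1-yl]-2-methoxy-4-methylbenzene F3, with the same quaternary configuration as 6. NaSEt in DMF at 120 °C cleaves the methyl ether and gives 6.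

2. Step 4 (cyclopropanation). The trisubstituted alkene sits next to a quaternary carbon, so delivery may be slow or not fully face-selective, and O-methylation can compete. The fallback sets out from 6 and comes back at 8, using a covalent tether instead of zinc coordination. The phenol of 6 is acylated with 2,5-dioxopyrrolidin-1-yl diazoacetate (Et3N, DMAP cat., CH2Cl2) to give 2-[(1R)-1,2-dimethylcyclopent-2-en-1-yl]-5-methylphenyl diazoacetate F4. Rh2(OAc)4 (1 mol %, CH2Cl2, slow addition) then effects intramolecular cyclopropanation, which can only occur on the aryl face. This gives the bridged seven-membered aryl lactone of 8 (phenol oxygen joined through C=O to cyclopropane carbon C6, carbonyl cis to C2) F5. i-Bu2AlH (1.1 equiv, CH2Cl2, −78 °C) reduces the aryl ester to 2-(2-hydroxy-4-methylphenyl)-1,2-dimethylbicyclo[3.1.0]hexane-6-carbaldehyde (ring configuration as in 8, CHO cis to C2, in equilibrium with its lactol) F6. RhCl(PPh3)3 (1.1 equiv, toluene, 110 °C; Tsuji–Wilkinson decarbonylation with retention) removes CO and gives 8.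

3. Step 2 (Mitsunobu). The activated allylic alcohol may ionise, giving partial racemisation or elimination. The fallback sets out from 1 and comes back at 4, forming the aryl–O bond instead of the alkyl–O bond so the carbinol centre is not touched. Ketone 1 is reduced with the (R)-configured CBS catalyst and BH3·SMe2 to give (1S)-2,3-dimethylcyclopent-2-en-1-ol F7. F7 is coupled with 3-iodotoluene in an Ullmann-type O-arylation (CuI 10 mol %, 3,4,7,8-tetramethyl-1,10-phenanthroline, Cs2CO3, toluene, 90 °C), which retains configuration and gives 4.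

Further compounds
F1 | step 3 | (1R)-2,3-dimethylcyclopent-2-en-1-yl pyridine-2-carboxylate | O=C(O[C@@H]1CCC(C)=C1C)c1ccccn1
F2 | step 3 | (2-methoxy-4-methylphenyl)magnesium bromide | COc1cc(C)ccc1[Mg]Br
F3 | step 3 | 1-[(1R)-1,2-dimethylcyclopent-2-en-1-yl]-2-methoxy-4-methylbenzene | Cc1ccc([C@]2(C)CCC=C2C)c(OC)c1
F4 | step 4 | 2-[(1R)-1,2-dimethylcyclopent-2-en-1-yl]-5-methylphenyl diazoacetate | Cc1ccc([C@]2(C)CCC=C2C)c(OC(=O)C=[N+]=[N-])c1
F5 | step 4 | bridged seven-membered aryl lactone of 8 (phenol O–C(=O)–C6, carbonyl cis to C2) | Cc1ccc2c(c1)OC(=O)[C@H]1[C@H]3CC[C@]2(C)[C@@]13C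
F6 | step 4 | 2-(2-hydroxy-4-methylphenyl)-1,2-dimethylbicyclo[3.1.0]hexane-6-carbaldehyde (ring configuration as in 8, CHO cis to C2) | Cc1ccc([C@]2(C)CC[C@@H]3[C@H](C=O)[C@@]32C)c(O)c1
F7 | step 2 | (1S)-2,3-dimethylcyclopent-2-en-1-ol | O[C@H]1CCC(C)=C1C
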